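**Retrosynthetic overview**

1. The target is the chain A–CH2–B–CH2–B–CH2–A. The strategy rests on ring A: C1 carries the propionyl group, C2 and C4 the enol oxygens, C3 the CH2 bridge, C5 two methyl groups and C6 the ketone. Because C5 is quaternary, ring A is a cyclohexadienone that cannot aromatise.
2. Last disconnection: acid hydrolysis of a fully masked tetramer (ring A: C4–OMe, C2–OSi(i-Pr)3, C1 dioxolane; rings B: six MOM ethers).
3. Key disconnection: both rings A, the last rings formed, arise together from a bis-cyclobutenone and two siloxyalkynes. The [2+2] step makes C6–C1 and C2–C3, and the 6π closure re-forms C5–C6.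
4. The bis-cyclobutenone comes from the MOM-protected central bis-aldehyde by reductive alkylation of 2,2-dimethylcyclobutane-1,3-dione (dimethylketene plus ethoxyacetylene, then hydrolysis) and O-methylation. Rings B come from phloroglucinol by propionylation, formylation and formaldehyde bridging.
5. The siloxyalkyne comes from bis(trimethylsilyl)acetylene and propionyl chloride by ketalisation, desilylation and acetylide oxidation/O-silylation.

Key step: step 13

Remark: the target has no stereocentre; rings A are drawn as one enol tautomer of a β,β'-triketone system, and the route delivers that tautomeric system.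

Remark on the masking groups: the C2 oxygen is carried as a triisopropylsilyl ynol ether because an ethyl ynol ether can lose ethylene by retro-ene reaction at the annulation temperature. The C4 oxygen is a methyl enol ether because O-methylation of the acidic enol is neutral and MOM-compatible. The propionyl group is a dioxolane installed before the ynol ether is made, because ketalising an alkoxy ynone would invite conjugate addition.

**Route**

Step 1
Reactants: 1 phloroglucinol; 2 propionyl chloride
Product: 3 1-(2,4,6-trihydroxyphenyl)propan-1-one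
Conditions: AlCl3 (3.5 equiv), PhNO2/CH2Cl2, 0 → 45 °C; aq. HCl work-up
Reagents that add atoms: none
Why: Friedel–Crafts C-acylation of the electron-rich arene should stop at the mono-ketone because the first acyl group deactivates the ring.

Step 2
Reactants: 3 1-(2,4,6-trihydroxyphenyl)propan-1-one
Product: 5 2,4,6-trihydroxy-3-propanoylbenzaldehyde, via aryl iminium chloride 4 (not isolated)
Conditions: POCl3 (1.1 equiv), DMF, EtOAc, 0 °C → rt; then H2O, 60 °C
Reagents that add atoms: N,N-dimethylformamide CN(C)C=O; water O
Why: Vilsmeier–Haack formylation of an acylphloroglucinol should stop after one formyl group because the iminium salt strongly deactivates the ring.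

Step 3
Reactants: 5 2,4,6-trihydroxy-3-propanoylbenzaldehyde (two molecules)
Product: 7 3,3'-methylenebis(2,4,6-trihydroxy-5-propanoylbenzaldehyde), via hydroxymethyl phenol 6 (not isolated)
Conditions: 37% aq. HCHO (0.5 equiv), KOH, H2O/MeOH, 0 °C → rt; then aq. HCl
Reagents that add atoms: formaldehyde C=O
Why: Base-mediated hydroxymethylation, loss of hydroxide to a quinone methide and Michael addition of a second phenolate is the classical formaldehyde bridging of acylphloroglucinols, and with one free ring carbon per molecule no oligomer can form.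

Step 4
Reactants: 7 3,3'-methylenebis(2,4,6-trihydroxy-5-propanoylbenzaldehyde)
Product: 8 3,3'-methylenebis[2,4,6-tris(methoxymethoxy)-5-propanoylbenzaldehyde]
Conditions: NaH (6.5 equiv, portionwise), MOMCl (8 equiv), DMF/THF, 0 °C → rt
Reagents that add atoms: chloromethyl methyl ether COCCl
Why: Williamson O-alkylation of the six acidic phenoxides should be clean because the fully substituted rings cannot be C-alkylated without dearomatisation, and the base is limited to the phenols to avoid ketone enolisation.

Step 5
Reactants: 9 isobutyryl chloride; 10 ethoxyacetylene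
Product: 12 3-ethoxy-4,4-dimethylcyclobut-2-en-1-one, via dimethylketene 11 (not isolated)
Conditions: Et3N, Et2O, 0 °C → rt (excess 10)
Reagents that add atoms: none
Why: Dehydrochlorination gives dimethylketene, which undergoes the known [2+2] cycloaddition with the alkynyl ether, the oxygen-free alkyne carbon bonding to the ketene carbonyl carbon.

Step 6
Reactants: 12 3-ethoxy-4,4-dimethylcyclobut-2-en-1-one
Product: 13 2,2-dimethylcyclobutane-1,3-dione (enol form 3-hydroxy-4,4-dimethylcyclobut-2-en-1-one)
Conditions: 1 M aq. HCl, THF, rt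
Reagents that add atoms: water O
Why: Acid hydrolysis of a vinylogous ester should give the strongly acidic, isolable dione.

Step 7
Reactants: 8 3,3'-methylenebis[2,4,6-tris(methoxymethoxy)-5-propanoylbenzaldehyde]; 13 2,2-dimethylcyclobutane-1,3-dione (2.2 equiv)
Product: 15 hexa-MOM central dimer bearing two (2-hydroxy-3,3-dimethyl-4-oxocyclobut-1-en-1-yl)methyl groups, via bis(alkylidene dione) 14 (not isolated)
Conditions: Hantzsch ester (2.4 equiv), L-proline (20 mol%), CH2Cl2, rt
Reagents that add atoms: none
Why: Three-component organocatalytic reductive alkylation of a cyclic 1,3-dione (Knoevenagel condensation, then conjugate transfer hydrogenation by the Hantzsch ester) should be selective for the aldehydes over the hindered aryl ketones and stop at mono-alkylation of each dione.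

Step 8
Reactants: 15 hexa-MOM central dimer bearing two (2-hydroxy-3,3-dimethyl-4-oxocyclobut-1-en-1-yl)methyl groups
Product: 16 hexa-MOM central dimer bearing two (2-methoxy-3,3-dimethyl-4-oxocyclobut-1-en-1-yl)methyl groups
Conditions: Me3SiCHN2 (2.5 equiv), MeOH/toluene, 0 °C
Reagents that add atoms: (trimethylsilyl)diazomethane C[Si](C)(C)C=[N+]=[N-]
Why: Diazoalkane O-methylation of a strongly acidic vinylogous acid is neutral and spares MOM ethers and aryl ketones, and since the two carbonyls of each dione are equivalent only one regioisomer can form.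

Step 9
Reactants: 17 bis(trimethylsilyl)acetylene; 2 propionyl chloride
Product: 18 1-(trimethylsilyl)pent-1-yn-3-one
Conditions: AlCl3, CH2Cl2, 0 °C
Reagents that add atoms: none
Why: Friedel–Crafts-type acylation with ipso-desilylation of the bis-silyl alkyne should stop after one acylation because the ynone is deactivated.

Step 10
Reactants: 18 1-(trimethylsilyl)pent-1-yn-3-one
Product: 19 2-ethyl-2-[(trimethylsilyl)ethynyl]-1,3-dioxolane
Conditions: HOCH2CH2OH, p-TsOH (cat.), benzene, reflux, Dean–Stark
Reagents that add atoms: ethylene glycol OCCO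
Why: Acid-catalysed ketalisation with water removal works on silyl-capped ynones because the silyl group suppresses conjugate addition of the diol.

Step 11
Reactants: 19 2-ethyl-2-[(trimethylsilyl)ethynyl]-1,3-dioxolane
Product: 20 2-ethyl-2-ethynyl-1,3-dioxolane
Conditions: K2CO3 (cat.), MeOH, rt
Reagents that add atoms: none
Why: Methanolysis of the alkynyl C–Si bond under mild base leaves the ketal untouched.

Step 12
Reactants: 20 2-ethyl-2-ethynyl-1,3-dioxolane
Product: 23 {[(2-ethyl-1,3-dioxolan-2-yl)ethynyl]oxy}tri(propan-2-yl)silane, via lithium acetylide 21 (not isolated), via lithium ynolate 22 (not isolated)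
Conditions: LiN(SiMe3)2 (2.1 equiv), THF, −78 °C; t-BuOOH (1.0 equiv), −78 → 0 °C; i-Pr3SiOTf (1.2 equiv), −78 → 0 °C
Reagents that add atoms: tert-butyl hydroperoxide CC(C)(C)OO; triisopropylsilyl trifluoromethanesulfonate CC(C)[Si](C(C)C)(C(C)C)OS(=O)(=O)C(F)(F)F
Why: Oxidation of a lithium acetylide by the lithium tert-butylperoxide oxenoid gives the ynolate, and the bulky silyl triflate traps it on oxygen, an established route to triisopropylsilyl ynol ethers.

Step 13
Reactants: 16 hexa-MOM central dimer bearing two (2-methoxy-3,3-dimethyl-4-oxocyclobut-1-en-1-yl)methyl groups; 23 {[(2-ethyl-1,3-dioxolan-2-yl)ethynyl]oxy}tri(propan-2-yl)silane (4 equiv)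
Product: 27 fully masked target with each ring A as a 4-methoxy-5,5-dimethyl-2-(triisopropylsilyloxy)cyclohexa-1,3-dien-6-one carrying the 2-ethyl-1,3-dioxolan-2-yl group at C1 and joined through C3–CH2 to the hexa-MOM central dimer, via bis(vinylketene) 24 (not isolated), via bis(4-alkenylcyclobutenone) 25 (not isolated), via bis(dienylketene) 26 (not isolated)
Conditions: toluene (0.05 M, degassed), 120 °C, sealed tube, Ar
Reagents that add atoms: none
Why: Proposed new method: each 3-methoxy-4,4-dimethylcyclobutenone should open thermally (4π electrocyclic, C5–C6 cleaved) to a vinylketene whose ketene carbon (C6) is attacked by the oxygen-free carbon of the siloxyalkyne, so that the [2+2] cycloaddition forms C6–C1 and C2–C3 with the dioxolane carbon at C1 next to the ketone, and the resulting 4-alkenylcyclobutenone reopens (4π) to a dienylketene. Each ring A then closes by thermal 6π electrocyclisation of that dienylketene, which re-forms the C5–C6 bond at the CMe2 terminus. The closest known reactions are the Danheiser benzannulation of cyclobutenones with siloxyalkynes and the cyclohexadienone annulation of β,β-disubstituted alkenyl Fischer carbene complexes with alkynes, which closes the same kind of dienylketene onto a disubstituted terminus; new here are the 4,4-dialkyl-3-alkoxycyclobutenone, the fully substituted ketene and the twofold reaction on one molecule. Because C5 is quaternary the dienone cannot tautomerise to a phenol and stays at the oxidation level of ring A. No stereocentre is formed, since the quaternary centre of the 4-alkenylcyclobutenone is erased in the second ring opening, and the reversibility of both ring openings should funnel either alkene geometry to the cyclisable (Z)-dienylketene. The step needs regioselectivity in the [2+2] addition, secured by the polarisation of the ynol ether, and chemoselectivity for the alkyne over ketene dimerisation, secured by excess electron-rich alkyne and dilution, while the strain of both four-membered rings drives the cascade.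

Step 14
Reactants: 27 fully masked target
Product: 28 target CNP0541376.0
Conditions: 3 M aq. HCl, THF/MeOH, 45 °C
Reagents that add atoms: water O
Why: Aqueous acid should cleave the two silyl enol ethers, hydrolyse the two vinylogous methyl esters and the two enol-activated dioxolanes and remove the six MOM acetals; the liberated formaldehyde finds no free ring carbon to attack.

**Compound list**

1 | phloroglucinol | Oc1cc(O)cc(O)c1 | starting material
2 | propionyl chloride | CCC(Cl)=O | starting material
3 | 1-(2,4,6-trihydroxyphenyl)propan-1-one | CCC(=O)c1c(O)cc(O)cc1O | intermediate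
4 | N,N-dimethyl aryl iminium chloride of 5 | CCC(=O)c1c(O)cc(O)c(C=[N+](C)C)c1O.[Cl-] | intermediate
5 | 2,4,6-trihydroxy-3-propanoylbenzaldehyde | CCC(=O)c1c(O)cc(O)c(C=O)c1O | intermediate
6 | 2,4,6-trihydroxy-3-(hydroxymethyl)-5-propanoylbenzaldehyde | CCC(=O)c1c(O)c(CO)c(O)c(C=O)c1O | intermediate
7 | 3,3'-methylenebis(2,4,6-trihydroxy-5-propanoylbenzaldehyde) | CCC(=O)c1c(O)c(C=O)c(O)c(Cc2c(O)c(C=O)c(O)c(C(=O)CC)c2O)c1O | intermediate
8 | 3,3'-methylenebis[2,4,6-tris(methoxymethoxy)-5-propanoylbenzaldehyde] | CCC(=O)c1c(OCOC)c(C=O)c(OCOC)c(Cc2c(OCOC)c(C=O)c(OCOC)c(C(=O)CC)c2OCOC)c1OCOC | intermediate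
9 | isobutyryl chloride | CC(C)C(Cl)=O | starting material
10 | ethoxyacetylene | C#COCC | starting material
11 | dimethylketene | CC(C)=C=O | intermediate
12 | 3-ethoxy-4,4-dimethylcyclobut-2-en-1-one | CCOC1=CC(=O)C1(C)C | intermediate
13 | 2,2-dimethylcyclobutane-1,3-dione | CC1(C)C(=O)CC1=O | intermediate
14 | hexa-MOM central dimer bearing two (3,3-dimethyl-2,4-dioxocyclobutylidene)methyl groups | CCC(=O)c1c(OCOC)c(C=C2C(=O)C(C)(C)C2=O)c(OCOC)c(Cc2c(OCOC)c(C=C3C(=O)C(C)(C)C3=O)c(OCOC)c(C(=O)CC)c2OCOC)c1OCOC | intermediate
15 | hexa-MOM central dimer bearing two (2-hydroxy-3,3-dimethyl-4-oxocyclobut-1-en-1-yl)methyl groups | CCC(=O)c1c(OCOC)c(CC2=C(O)C(C)(C)C2=O)c(OCOC)c(Cc2c(OCOC)c(CC3=C(O)C(C)(C)C3=O)c(OCOC)c(C(=O)CC)c2OCOC)c1OCOC | intermediate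
16 | hexa-MOM central dimer bearing two (2-methoxy-3,3-dimethyl-4-oxocyclobut-1-en-1-yl)methyl groups | CCC(=O)c1c(OCOC)c(CC2=C(OC)C(C)(C)C2=O)c(OCOC)c(Cc2c(OCOC)c(CC3=C(OC)C(C)(C)C3=O)c(OCOC)c(C(=O)CC)c2OCOC)c1OCOC | intermediate
17 | bis(trimethylsilyl)acetylene | C[Si](C)(C)C#C[Si](C)(C)C | starting material
18 | 1-(trimethylsilyl)pent-1-yn-3-one | CCC(=O)C#C[Si](C)(C)C | intermediate
19 | 2-ethyl-2-[(trimethylsilyl)ethynyl]-1,3-dioxolane | CCC1(C#C[Si](C)(C)C)OCCO1 | intermediate
20 | 2-ethyl-2-ethynyl-1,3-dioxolane | CCC1(C#C)OCCO1 | intermediate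
21 | lithium (2-ethyl-1,3-dioxolan-2-yl)acetylide | CCC1(C#C[Li])OCCO1 | intermediate
22 | lithium 2-(2-ethyl-1,3-dioxolan-2-yl)ethynolate | CCC1(C#CO[Li])OCCO1 | intermediate
23 | {[(2-ethyl-1,3-dioxolan-2-yl)ethynyl]oxy}tri(propan-2-yl)silane | CCC1(C#CO[Si](C(C)C)(C(C)C)C(C)C)OCCO1 | intermediate
24 | bis(vinylketene) from twofold ring opening of 16 | CCC(=O)c1c(OCOC)c(CC(=C=O)C(OC)=C(C)C)c(OCOC)c(Cc2c(OCOC)c(CC(=C=O)C(OC)=C(C)C)c(OCOC)c(C(=O)CC)c2OCOC)c1OCOC | intermediate
25 | bis(4-alkenylcyclobutenone) [2+2] adduct (mixture of diastereomers at the transient quaternary ring carbons) | CCC(=O)c1c(OCOC)c(CC2(C(OC)=C(C)C)C(=O)C(C3(CC)OCCO3)=C2O[Si](C(C)C)(C(C)C)C(C)C)c(OCOC)c(Cc2c(OCOC)c(CC3(C(OC)=C(C)C)C(=O)C(C4(CC)OCCO4)=C3O[Si](C(C)C)(C(C)C)C(C)C)c(OCOC)c(C(=O)CC)c2OCOC)c1OCOC | intermediate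
26 | bis(dienylketene) | CCC(=O)c1c(OCOC)c(CC(=C(O[Si](C(C)C)(C(C)C)C(C)C)C(=C=O)C2(CC)OCCO2)C(OC)=C(C)C)c(OCOC)c(Cc2c(OCOC)c(CC(=C(O[Si](C(C)C)(C(C)C)C(C)C)C(=C=O)C3(CC)OCCO3)C(OC)=C(C)C)c(OCOC)c(C(=O)CC)c2OCOC)c1OCOC | intermediate
27 | fully masked target (ring A: C1 dioxolane, C2 OSi(i-Pr)3, C4 OMe; rings B: MOM ethers) | CCC(=O)c1c(OCOC)c(CC2=C(OC)C(C)(C)C(=O)C(C3(CC)OCCO3)=C2O[Si](C(C)C)(C(C)C)C(C)C)c(OCOC)c(Cc2c(OCOC)c(CC3=C(OC)C(C)(C)C(=O)C(C4(CC)OCCO4)=C3O[Si](C(C)C)(C(C)C)C(C)C)c(OCOC)c(C(=O)CC)c2OCOC)c1OCOC | intermediate
28 | CNP0541376.0 | CCC(=O)C1=C(O)C(Cc2c(O)c(Cc3c(O)c(CC4=C(O)C(C)(C)C(=O)C(C(=O)CC)=C4O)c(O)c(C(=O)CC)c3O)c(O)c(C(=O)CC)c2O)=C(O)C(C)(C)C1=O | target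

**Step count and risks**

Total step count: 14. Longest linear sequence: 8 steps (steps 1, 2, 3, 4, 7, 8, 13, 14).

Steps most likely to fail:

1. Step 13. The [2+2] addition joins a fully substituted ketene to an alkyne carbon that carries a quaternary ketal carbon and may be slow. The vinylketene can then escape by a [1,5]-hydrogen shift from its cis methyl group or by oligomerisation, or the reaction can stop after one of the two annulations. Fallback by known chemistry, setting out from 3 and coming back at 28: 3 is bridged with aqueous formaldehyde (0.5 equiv, dilute KOH) to 3,3'-methylenebis(2,4,6-trihydroxypropiophenone) F1. A second portion of 3 is gem-dimethylated (MeI, NaOMe, MeOH) to propionylfilicinic acid F2. F1, F2 (2 equiv) and formaldehyde (2 equiv) are then condensed in dilute aqueous KOH, the classical methylene bridging of acylfilicinic acids with acylphloroglucinols. This should give 28 directly after separation from homo-coupled products.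

2. Step 7. Condensation at the doubly ortho-substituted, electron-rich aldehydes may be sluggish. The amine catalyst may open the strained dione by retro-Claisen cleavage, and a second dione may add to the alkylidene intermediate before it is reduced. Fallback, setting out from 8 and coming back at 15: the aldehydes of 8 are reduced chemoselectively (NaBH4, MeOH, −20 °C) to the bis(benzylic alcohol) F3. Its highly stabilised benzylic cations, formed under the mild acidity of dione 13 itself (MeNO2, 40 °C), then C-benzylate 13 in a dehydrative SN1 alkylation to give 15.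

3. Step 14. Hot aqueous acid may cleave or scramble the methylene bridges by retro-Friedel–Crafts reaction before the vinylogous methyl esters are fully hydrolysed. Fallback, setting out from 27 and coming back at 28: the ring A oxygens are unmasked without acid, the silyl enol ethers by n-Bu4NF (THF, 0 °C) and the methyl enol ethers by SN2 demethylation with LiI (EtOAc, 70 °C). This gives the hexa-MOM bis-ketal with free ring A enols F4. Its MOM acetals and enol-activated dioxolanes are then removed by brief methanolysis (1 M HCl in wet MeOH, rt) to give 28.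

**Further compounds**

F1 | step 13 | 3,3'-methylenebis(2,4,6-trihydroxypropiophenone) | CCC(=O)c1c(O)cc(O)c(Cc2c(O)cc(O)c(C(=O)CC)c2O)c1O
F2 | step 13 | propionylfilicinic acid (3,5-dihydroxy-4,4-dimethyl-2-propanoylcyclohexa-2,5-dien-1-one) | CCC(=O)C1=C(O)C=C(O)C(C)(C)C1=O
F3 | step 7 | hexa-MOM central dimer bearing two hydroxymethyl groups | CCC(=O)c1c(OCOC)c(CO)c(OCOC)c(Cc2c(OCOC)c(CO)c(OCOC)c(C(=O)CC)c2OCOC)c1OCOC
F4 | step 14 | hexa-MOM bis-ketal with free ring A enols | CCC(=O)c1c(OCOC)c(CC2=C(O)C(C)(C)C(=O)C(C3(CC)OCCO3)=C2O)c(OCOC)c(Cc2c(OCOC)c(CC3=C(O)C(C)(C)C(=O)C(C4(CC)OCCO4)=C3O)c(OCOC)c(C(=O)CC)c2OCOC)c1OCOC
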